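**Locants and shorthand.** Left half: 1-benzoxepine numbering with primes (O1′, C2′, C3′, C4′, C5′, C5a′, C6′, C7′, C8′, C9′, C9a′); ring A is the oxepane, ring B the cyclohexane. Right half: azulene numbering (C1–C3, C3a, C4–C8, C8a); ring C is the cycloheptenone, ring D the cyclopentane. In names, BxSi = (3S,5aR,6R,7S,9aR)-3-[(tert-butyldimethylsilyl)oxy]-2,2,5a,7-tetramethyl-7-[(triethylsilyl)oxy]decahydro-1-benzoxepin-6-yl and BxOH = (3S,5aR,6R,7S,9aR)-3,7-dihydroxy-2,2,5a,7-tetramethyldecahydro-1-benzoxepin-6-yl.

## The problem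

The target joins a trans-fused perhydro-1-benzoxepine (oxepane ring A on cyclohexane ring B) through a CH2CH2 bridge from C6′ to C5 of a cis-fused hexahydroazulen-7-one (cycloheptenone ring C, cyclopentane ring D). It has eight stereocentres, five on the left (C3′, C5a′, C6′, C7′, C9a′) and three on the right (C1, C3a, C8a). The bridge insulates the two sets, so neither half can control the other and each must take its absolute configuration from its own reagent-controlled step. On the left, the trans fusion (C5a′/C9a′) can come from one (E)-epoxide, C6′ is epimerisable next to a C7′ ketone and prefers the equatorial position, and C7′ then follows from equatorial methyl attack. C3′, however, has its hydroxyl cis to the angular methyl group, which for an epoxide-derived oxepane means that the C2′–C3′ oxirane and the C5a′–C9a′ oxirane have opposite sense and cannot come from one epoxidation. On the right, C3a can control C8a and C1, but C3a itself sits next to the quaternary C4 and needs reagent control. The sensitive groups are two tertiary alcohols (the C7′ alkoxide closes a tetrahydrofuran onto any leaving group at the bridge terminus), a tetrasubstituted enone, and, in late intermediates, a cross-conjugated dienone beside a methyl ketone that will not tolerate base. The feature that makes the key step possible is in ring D: the carbinol carbon C1 is bonded to the fusion carbon C8a, which lies β to the ring C carbonyl C7 through C8, and the other fusion carbon C3a already carries the three-atom tether to C1. C1–C8a is therefore the bond a ketyl at C1 makes with the β-carbon of a C7 enone.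

## Retrosynthesis

**34 ⇒ 33.** The C1–C8a bond is cut, opening ring D to the cycloheptadienone methyl ketone 33. An aldol cut is not possible because C8a is β, not α, to the carbonyl, and cutting C3a–C8a or C1–C2 would not use the carbonyl at all. The cut removes one ring and two stereocentres and leaves a monocyclic right half with a single stereocentre. The forward reaction (SmI2) must choose the disubstituted enone, close cis, place the hydroxyl anti to C8 and tolerate the free hydroxyls, so that nothing follows it.

**33 ⇒ 32 ⇒ 30 ⇒ 29 ⇒ 26 + 27.** After unmasking (32 is the dioxolane and bis-silyl ether of 33), one ring carbon is removed and the side-chain bond at C5 of the cycloheptadienone is cut. The seven-membered dienone comes from siloxycyclopropane 30, this from silyl enol ether 29, and 29 from conjugate addition of the Grignard reagent of bromide 27 to the six-membered cross-conjugated dienone 26. A direct synthesis of a 5-substituted cyclohepta-2,6-dienone has no comparable entry. Here the conjugate addition gives exactly the enolate needed for the one-carbon insertion, and the insertion regenerates the enone that the key step needs as acceptor. The forward step must add only to the disubstituted enone and must set the C5 configuration by the catalyst.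

**26 ⇒ 24 ⇒ 17 + 21.** Dienone 26 comes from enone 24 by dehydrogenation. In 24 the bond between the bridge and ring C is cut (Stork–Danheiser): alkyl iodide 17 as its alkyllithium and vinylogous ester 21. The neighbouring option, cross-coupling with a β-leaving-group enone, fails on regiochemistry because the leaving group would have to sit on the oxygen next to the gem-dimethyl group. The carbonyl transposition of the Stork–Danheiser sequence puts the bridge there automatically. Both fragments are of moderate size and 21 is achiral. The forward step needs a primary alkyllithium whose tertiary C7′ oxygen is capped.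

**21 ⇒ 19 ⇒ 18.** The gem-dimethyl group is removed (two α′-methylations), and vinylogous ester 19 comes from 2-methylcyclohexane-1,3-dione 18. No stereochemistry is involved.

**17 ⇒ 16 ⇒ 15 ⇒ 14 ⇒ 13.** Functional group changes (iodide from alcohol 16, debenzylation of 15, silylation of 14) lead back to the C7′–CH3 bond, which is cut to ketone 13. The alternative, hydration of a C7′ exocyclic alkene, would deliver oxygen from the open equatorial side and give the wrong epimer. Methyl addition to the ketone is steered by the axial angular methyl group to the equatorial side, giving the axial hydroxyl required.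

**13 ⇒ 12.** The O1′–C2′ bond and the C5a′–C6′ bond are cut together, opening rings A and B to the acyclic bis-epoxy enol silyl ether 12. A stepwise closure of the oxepane from a C9a′ hydroxyl and an epoxide would have to win a 7-endo against a 6-exo opening. In the cascade the O–CMe2 bond forms through a six-membered transition state from an epoxide oxygen, and the epoxonium ion is then opened by carbon. An enol silyl ether is chosen as the carbon nucleophile over an allylsilane because it gives the C7′ ketone directly. The precursor is acyclic with three stereocentres, all in oxiranes.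

**12 ⇒ 11 ⇒ 10 ⇒ 8 + 9; 8 ⇒ 5 + 6; 5 ⇒ 3 ⇒ 2 ⇒ 1.** The enol ether comes from enone 11 by 1,4-hydrosilylation, which fixes its regiochemistry. The internal oxirane of 11 is removed to give 10, the enone is cut to keto phosphonate 8 and benzyloxyacetaldehyde 9, and 8 is cut at the allylic carbon to bromide 5 and phosphonate 6. Bromide 5 comes by way of alcohol 3 and acetate 2 from geranyl acetate 1. Because the two oxiranes must have opposite sense, they are introduced in separate steps with antipodal Shi ketones. The distal one is made first, while the allylic acetate deactivates the other alkene, and the internal one later, when it is the only electron-rich alkene left.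

## Roads not taken

**Alternative 1:** The cuts are the bond from the quaternary C5a′ to the ring A chain and the bond from C6′ to the bridge. In the forward step the copper-activated Grignard reagent A2 adds to the β-carbon of silyloxy enone A1 anti to the silyloxy group, and the resulting silyl enol ether adds to methyl acrylate A3 to give keto ester A4. No ring closes.
- *Merits:* the quaternary centre and C6′ are set in one operation with a well-understood anti sense, and the C7′ ketone is already in place.
- *Weak points for this target:* ring A is still open, and closing it from the C9a′ hydroxyl and a later epoxide of the prenyl-type alkene is a 7-endo opening in competition with 6-exo closure to a tetrahydropyran. The Michael step engages an enol ether carbon beside the new quaternary centre. The bridge arrives as a three-carbon ester whose third carbon must become C5 of ring C, so ring C would have to be built on the ester and not brought in complete. A1 must be made enantiopure.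
- *Comparison:* A4 reaches the ring B ketone in fewer operations than the chosen route needs to reach 13 and without a Lewis-acid cascade, and in that respect it is the better road. The chosen plan sets against it that the oxepane is formed by an epoxonium relay whose regiochemistry is built in, and that its bridge ends in an iodide that meets a finished ring C precursor.

**Alternative 2:** The cuts are O1′–C2′ and C5a′–C6′, as in step 8 of the chosen route. In the forward step BF3·OEt2 makes the internal epoxide oxygen of bis-epoxide A5 open the terminal epoxide at its CMe2 carbon, and the allylsilane opens the epoxonium ion at the C–Me carbon to give A6 with an exocyclic methylene on ring B.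
- *Merits:* rings A and B and three stereocentres in one step, by a reaction type that is established for this ring system.
- *Weak points for this target:* A6 needs oxidative cleavage of the methylene before the methyl group can be added, and A5 needs a trisubstituted allylsilane of defined geometry. A6 as drawn has the C3′ hydroxyl cis to the angular methyl group, which requires a (3S) terminal and an (R,R) internal oxirane in A5. One antipode of a Shi ketone gives the same descriptor at both CH carbons, so a one-pot double epoxidation is excluded and the stated economy is partly lost. As a strategy it also leaves rings C and D unsolved.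
- *Comparison:* for the left half this road is as good as the chosen one, and the chosen plan does not compete with it: step 8 uses the same epoxonium relay, only with an enol silyl ether as terminator so that the ketone is obtained directly, and the allylsilane is kept as the fallback for that step. What is not taken is the choice of this cascade as the step that carries the synthesis.

**Alternative 3:** The cut is the bond between the two future fusion carbons C3a and C8a. (R)-Linalool A7 is converted into the silyl-protected dienoate A8. On heating or with Et2AlCl its prenyl alkene acts as ene donor toward the enoate, closing ring D to the cis-cyclopentane A9 while a methyl hydrogen passes to the carbon next to the ester.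
- *Merits:* C1 comes from the chiral pool with the correct configuration, both fusion carbons are set relative to it, and no reductive chemoselectivity problem arises.
- *Weak points for this target:* the ene reaction of an unactivated 1,6-diene needs forcing conditions, and a Lewis acid endangers the tertiary silyl ether. The isopropenyl carbon of A9 must still become the quaternary C4 by another C–C bond formation, and the seven-membered ring with its tetrasubstituted enone must then be closed between that carbon and the ester carbon while the left half is attached at a fully substituted alkene. That is a long and congested sequence after the key step.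
- *Comparison:* in absolute stereocontrol of ring D this road is better than the chosen plan, which depends on a catalyst-controlled conjugate addition (step 17) for C3a. The chosen plan sets against it that ring C arrives complete with the tetrasubstituted enone and with the left half attached, and that ring D closes in the last step with nothing to follow.

Key step: step 21

Remark (assumption on the chemistry): the configuration at C3′ is taken as written, with the hydroxyl cis to the C5a′ methyl group; this is what requires two epoxidations of opposite sense.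

## Route

Step 1
Reactants: 1 geranyl acetate [(2E)-3,7-dimethylocta-2,6-dien-1-yl acetate]
Product: 2 (2E)-5-[(2S)-3,3-dimethyloxiran-2-yl]-3-methylpent-2-en-1-yl acetate
Conditions: Shi ketone of the L-series (1,2:4,5-di-O-isopropylidene-β-L-erythro-2,3-hexodiulo-2,6-pyranose, 30 mol %), KHSO5 (as 2KHSO5·KHSO4·K2SO4), K2CO3, n-Bu4NHSO4, MeCN–CH2(OMe)2, aq. Na2B4O7/Na2EDTA, 0 °C
Reagents that add atoms: potassium peroxymonosulfate, [K+].[O-]S(=O)(=O)OO
Why: Shi epoxidation; the allylic acetate deactivates the proximal alkene so that only the distal isopropylidene alkene reacts, and the L-configured ketone should give the (S)-oxirane through the usual spiro transition state (the D-ketone gives R at the CH carbon of such alkenes).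

Step 2
Reactants: 2 (2E)-5-[(2S)-3,3-dimethyloxiran-2-yl]-3-methylpent-2-en-1-yl acetate
Product: 3 (2E)-5-[(2S)-3,3-dimethyloxiran-2-yl]-3-methylpent-2-en-1-ol
Conditions: K2CO3 (cat.), MeOH, 0 °C to rt
Reagents that add atoms: none
Why: Base-catalysed transesterification of a primary acetate; the trisubstituted oxirane is inert to carbonate in methanol at this temperature.

Step 3
Reactants: 3 (2E)-5-[(2S)-3,3-dimethyloxiran-2-yl]-3-methylpent-2-en-1-ol
Product: 5 (2S)-3-[(3E)-5-bromo-3-methylpent-3-en-1-yl]-2,2-dimethyloxirane, via allylic mesylate 4 (not isolated)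
Conditions: MsCl, Et3N, THF, −40 °C; then LiBr, THF, 0 °C
Reagents that add atoms: lithium bromide, [Li+].[Br-]
Why: Mesylation and SN2 displacement by bromide at a primary allylic carbon under non-acidic conditions that the oxirane tolerates; no stereocentre is touched.

Step 4
Reactants: 6 dimethyl (2-oxopropyl)phosphonate; 5 (2S)-3-[(3E)-5-bromo-3-methylpent-3-en-1-yl]-2,2-dimethyloxirane
Product: 8 dimethyl {(5E)-8-[(2S)-3,3-dimethyloxiran-2-yl]-6-methyl-2-oxooct-5-en-1-yl}phosphonate, via phosphonate dianion 7 (not isolated)
Conditions: NaH, THF, 0 °C; n-BuLi, 0 °C; then 5, 0 °C to rt; aq. NH4Cl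
Reagents that add atoms: none
Why: γ-Alkylation of a β-keto phosphonate dianion; the more basic terminal carbanion displaces the allylic bromide by SN2 and the remote oxirane is a spectator.

Step 5
Reactants: 8 dimethyl {(5E)-8-[(2S)-3,3-dimethyloxiran-2-yl]-6-methyl-2-oxooct-5-en-1-yl}phosphonate; 9 benzyloxyacetaldehyde
Product: 10 (2E,7E)-1-(benzyloxy)-10-[(2S)-3,3-dimethyloxiran-2-yl]-8-methyldeca-2,7-dien-4-one
Conditions: LiCl, i-Pr2NEt, MeCN, rt
Reagents that add atoms: none
Why: Horner–Wadsworth–Emmons olefination under mild LiCl/amine conditions should give the (E)-enone without isomerising the γ-benzyloxy enone or touching the oxirane.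

Step 6
Reactants: 10 (2E,7E)-1-(benzyloxy)-10-[(2S)-3,3-dimethyloxiran-2-yl]-8-methyldeca-2,7-dien-4-one
Product: 11 (2E)-1-(benzyloxy)-6-[(2R,3R)-3-{2-[(2S)-3,3-dimethyloxiran-2-yl]ethyl}-3-methyloxiran-2-yl]hex-2-en-4-one
Conditions: Shi ketone of the D-series (D-fructose-derived, 30 mol %), KHSO5 (as 2KHSO5·KHSO4·K2SO4), K2CO3, n-Bu4NHSO4, MeCN–CH2(OMe)2, aq. Na2B4O7/Na2EDTA, 0 °C
Reagents that add atoms: potassium peroxymonosulfate, [K+].[O-]S(=O)(=O)OO
Why: Second Shi epoxidation; the trisubstituted alkene is now the only electron-rich alkene (the enone alkene does not react with the electrophilic dioxirane), and the D-configured ketone should give the (R,R)-oxirane, opposite in sense to that of step 1. Control is by the reagent, since the existing oxirane is too remote to interfere.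

Step 7
Reactants: 11 (2E)-1-(benzyloxy)-6-[(2R,3R)-3-{2-[(2S)-3,3-dimethyloxiran-2-yl]ethyl}-3-methyloxiran-2-yl]hex-2-en-4-one
Product: 12 {[(3Z)-1-(benzyloxy)-6-[(2R,3R)-3-{2-[(2S)-3,3-dimethyloxiran-2-yl]ethyl}-3-methyloxiran-2-yl]hex-3-en-4-yl]oxy}(tert-butyl)dimethylsilane
Conditions: t-BuMe2SiH, Pt2[(CH2=CHSiMe2)2O]3 (cat., zerovalent platinum), toluene, 60 °C
Reagents that add atoms: tert-butyldimethylsilane, C[SiH](C)C(C)(C)C
Why: Platinum-catalysed 1,4-hydrosilylation of an enone puts hydrogen on the β-carbon and silicon on oxygen, giving the (Z)-silyl enol ether regiospecifically under neutral conditions that spare both oxiranes.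

Step 8
Reactants: 12 {[(3Z)-1-(benzyloxy)-6-[(2R,3R)-3-{2-[(2S)-3,3-dimethyloxiran-2-yl]ethyl}-3-methyloxiran-2-yl]hex-3-en-4-yl]oxy}(tert-butyl)dimethylsilane
Product: 13 (3S,5aR,6R,9aR)-6-[2-(benzyloxy)ethyl]-3-[(tert-butyldimethylsilyl)oxy]-2,2,5a-trimethyloctahydro-1-benzoxepin-7(2H)-one
Conditions: TBSOTf (0.3 equiv), 2,6-di-tert-butyl-4-methylpyridine, CH2Cl2, −78 °C
Reagents that add atoms: none
Why: Lewis-acid-initiated tandem oxa-/carbacyclisation of a 1,5-diepoxide ending in an enol silyl ether: silylation of the terminal oxirane lets the internal oxirane oxygen attack the CMe2 carbon, and the enol ether carbon opens the epoxonium ion at its C–Me carbon, closing rings A and B together. C3′ and C9a′ keep their epoxide configurations, C5a′ is inverted by anti opening (hence the trans fusion), and C6′ takes its chain equatorial through a chair transition state from the (Z)-enol ether and is epimerisable in any case. The step is a net isomerisation, because the silyl group released from the oxocarbenium ion activates the next molecule.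

Step 9
Reactants: 13 (3S,5aR,6R,9aR)-6-[2-(benzyloxy)ethyl]-3-[(tert-butyldimethylsilyl)oxy]-2,2,5a-trimethyloctahydro-1-benzoxepin-7(2H)-one
Product: 14 (3S,5aR,6R,7S,9aR)-6-[2-(benzyloxy)ethyl]-3-[(tert-butyldimethylsilyl)oxy]-2,2,5a,7-tetramethyldecahydro-1-benzoxepin-7-ol
Conditions: MeMgBr, CeCl3, THF, −78 °C
Reagents that add atoms: methylmagnesium bromide, C[Mg]Br
Why: 1,2-Addition of a methyl organometallic, with CeCl3 to suppress enolisation of the α-branched ketone; the axial trajectory is blocked by the 1,3-diaxial angular methyl group, so methyl enters equatorially and the hydroxyl is axial (7S).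

Step 10
Reactants: 14 (3S,5aR,6R,7S,9aR)-6-[2-(benzyloxy)ethyl]-3-[(tert-butyldimethylsilyl)oxy]-2,2,5a,7-tetramethyldecahydro-1-benzoxepin-7-ol
Product: 15 benzyl 2-(BxSi)ethyl ether
Conditions: TESOTf, 2,6-lutidine, CH2Cl2, 0 °C to rt
Reagents that add atoms: triethylsilyl trifluoromethanesulfonate, CC[Si](CC)(CC)OS(=O)(=O)C(F)(F)F
Why: Silylation of a hindered tertiary alcohol with a silyl triflate; the cap prevents the C7′ alkoxide from closing a tetrahydrofuran onto the bridge terminus in steps 12 and 15.

Step 11
Reactants: 15 benzyl 2-(BxSi)ethyl ether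
Product: 16 2-(BxSi)ethan-1-ol
Conditions: H2 (1 atm), Pd/C, EtOAc, rt
Reagents that add atoms: none
Why: Hydrogenolysis of a benzyl ether; the molecule contains no alkene at this stage, and both silyl ethers survive in a non-protic solvent.

Step 12
Reactants: 16 2-(BxSi)ethan-1-ol
Product: 17 (3S,5aR,6R,7S,9aR)-3-[(tert-butyldimethylsilyl)oxy]-6-(2-iodoethyl)-2,2,5a,7-tetramethyl-7-[(triethylsilyl)oxy]decahydro-1-benzoxepine
Conditions: I2, PPh3, imidazole, CH2Cl2, 0 °C to rt
Reagents that add atoms: iodine, II
Why: Appel-type iodination of a primary alcohol under imidazole-buffered conditions that leave the silyl ethers in place.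

Step 13
Reactants: 18 2-methylcyclohexane-1,3-dione
Product: 19 3-ethoxy-2-methylcyclohex-2-en-1-one
Conditions: EtOH, TsOH·H2O (cat.), toluene, reflux, Dean–Stark
Reagents that add atoms: ethanol, CCO
Why: Acid-catalysed enol etherification of a cyclic 1,3-dione (vinylogous ester formation) with azeotropic removal of water.

Step 14
Reactants: 19 3-ethoxy-2-methylcyclohex-2-en-1-one
Product: 21 3-ethoxy-2,6,6-trimethylcyclohex-2-en-1-one, via monomethyl vinylogous ester 20 (not isolated)
Conditions: LiN(i-Pr)2, THF, −78 °C, MeI; then LiN(i-Pr)2, MeI, −78 to 0 °C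
Reagents that add atoms: iodomethane, CI
Why: Kinetic α′-deprotonation of a vinylogous ester and methylation, done twice in one flask; the second deprotonation again takes place at C6, the only position α to the carbonyl.

Step 15
Reactants: 17 (3S,5aR,6R,7S,9aR)-3-[(tert-butyldimethylsilyl)oxy]-6-(2-iodoethyl)-2,2,5a,7-tetramethyl-7-[(triethylsilyl)oxy]decahydro-1-benzoxepine; 21 3-ethoxy-2,6,6-trimethylcyclohex-2-en-1-one
Product: 24 3-[2-(BxSi)ethyl]-2,4,4-trimethylcyclohex-2-en-1-one, via alkyllithium 22 (not isolated), via lithium carbinolate 23 (not isolated)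
Conditions: t-BuLi (2.1 equiv), Et2O–pentane, −78 °C; then 21 (excess), −78 to 0 °C; then 1 M aq. HCl, THF, 0 °C
Reagents that add atoms: none
Why: Stork–Danheiser sequence: iodine–lithium exchange gives the primary alkyllithium, which adds 1,2 to the vinylogous ester carbonyl, and aqueous acid hydrolyses the enol ether and dehydrates the carbinol to the transposed enone, with the bridge on the carbon next to the gem-dimethyl group. The carbinol centre formed on the way is destroyed again.

Step 16
Reactants: 24 3-[2-(BxSi)ethyl]-2,4,4-trimethylcyclohex-2-en-1-one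
Product: 26 3-[2-(BxSi)ethyl]-2,4,4-trimethylcyclohexa-2,5-dien-1-one, via silyl dienol ether 25 (not isolated)
Conditions: LiN(i-Pr)2, TMSCl, THF, −78 °C; then Pd(OAc)2 (1.05 equiv), MeCN, rt
Reagents that add atoms: none
Why: Saegusa–Ito dehydrogenation: kinetic α′-enolisation, silylation and oxidation of the silyl dienol ether by Pd(OAc)2 give the cross-conjugated dienone, which cannot tautomerise to a phenol because C4 is quaternary.

Step 17
Reactants: 26 3-[2-(BxSi)ethyl]-2,4,4-trimethylcyclohexa-2,5-dien-1-one; 27 2-(2-bromoethyl)-2-methyl-1,3-dioxolane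
Product: 29 trimethyl({(3R)-4,4,6-trimethyl-3-[2-(2-methyl-1,3-dioxolan-2-yl)ethyl]-5-[2-(BxSi)ethyl]cyclohexa-1,5-dien-1-yl}oxy)silane, via Grignard reagent 28 (not isolated)
Conditions: 27, Mg, Et2O–THF, below 25 °C; then 26, CuBr·SMe2 (5 mol %), (R)-1-[(SP)-2-(diphenylphosphino)ferrocenyl]ethyldicyclohexylphosphine (6 mol %; the antipode is used if it is the one that gives the 3R product), t-BuOMe, −75 °C; then TMSCl, Et3N, HMPA, −75 to 0 °C
Reagents that add atoms: chlorotrimethylsilane, C[Si](C)(C)Cl
Why: Copper-catalysed enantioselective conjugate addition of a Grignard reagent: only the disubstituted enone has an accessible β-carbon, and the face is chosen by the chiral diphosphine–copper complex because the left-half stereocentres are too remote to matter. Silylation traps the enolate regiospecifically for the ring enlargement.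

Step 18
Reactants: 29 trimethyl({(3R)-4,4,6-trimethyl-3-[2-(2-methyl-1,3-dioxolan-2-yl)ethyl]-5-[2-(BxSi)ethyl]cyclohexa-1,5-dien-1-yl}oxy)silane
Product: 30 (5R)-2,4,4-trimethyl-5-[2-(2-methyl-1,3-dioxolan-2-yl)ethyl]-3-[2-(BxSi)ethyl]-1-[(trimethylsilyl)oxy]bicyclo[4.1.0]hept-2-ene (configuration at C1 and C6 not specified)
Conditions: Et2Zn, CH2I2, CH2Cl2, 0 °C
Reagents that add atoms: diiodomethane, ICI
Why: Simmons–Smith cyclopropanation of the electron-rich silyl enol ether double bond in preference to the hindered tetrasubstituted alkene; the configuration of the two new cyclopropane carbons does not matter because both centres are lost in step 19.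

Step 19
Reactants: 30 (5R)-2,4,4-trimethyl-5-[2-(2-methyl-1,3-dioxolan-2-yl)ethyl]-3-[2-(BxSi)ethyl]-1-[(trimethylsilyl)oxy]bicyclo[4.1.0]hept-2-ene
Product: 32 (5R)-2,4,4-trimethyl-5-[2-(2-methyl-1,3-dioxolan-2-yl)ethyl]-3-[2-(BxSi)ethyl]cyclohepta-2,6-dien-1-one, via β-chloro ketone 31 (not isolated)
Conditions: FeCl3 (2.2 equiv), pyridine, DMF, 0 °C; then NaOAc, MeOH, 65 °C
Reagents that add atoms: none
Why: Oxidative ring enlargement of a siloxycyclopropane (Saegusa ring expansion): FeCl3 oxidises the cyclopropanol silyl ether, the internal bond cleaves to the ring-enlarged β-keto radical, which is chlorinated, and acetate eliminates HCl to the cycloheptadienone. C5 is not touched.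

Step 20
Reactants: 32 (5R)-2,4,4-trimethyl-5-[2-(2-methyl-1,3-dioxolan-2-yl)ethyl]-3-[2-(BxSi)ethyl]cyclohepta-2,6-dien-1-one
Product: 33 (5R)-2,4,4-trimethyl-5-(3-oxobutyl)-3-[2-(BxOH)ethyl]cyclohepta-2,6-dien-1-one
Conditions: 3 M aq. HCl, THF, rt
Reagents that add atoms: water, O
Why: Acidic hydrolysis removes the dioxolane and both silyl ethers in one operation; dilute acid at room temperature should be tolerated by the tertiary alcohols and avoids the base-mediated Michael cyclisation of the methyl ketone onto the dienone.

Step 21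
Reactants: 33 (5R)-2,4,4-trimethyl-5-(3-oxobutyl)-3-[2-(BxOH)ethyl]cyclohepta-2,6-dien-1-one
Product: 34 (1R,3aR,8aR)-1-hydroxy-1,4,4,6-tetramethyl-5-[2-(BxOH)ethyl]-2,3,3a,4,8,8a-hexahydroazulen-7(1H)-one (target)
Conditions: SmI2 (2.2 equiv), HMPA, THF, −78 °C; then aq. NH4Cl
Reagents that add atoms: none
Why: This is a ketone–enone reductive cyclisation with SmI2; the closest known reaction type is the samarium ketyl–olefin cyclisation of a ketone onto an activated alkene to give a cis-fused cyclopentanol. One electron from divalent samarium gives either the ketyl of the methyl ketone or the radical anion of the dienone, and both lead to the same bond, between the carbinol carbon (future C1) and C6 of the dienone, the β-carbon of the disubstituted enone (future C8a). Ring D closes 5-exo-trig. A second electron gives a trivalent samarium dienolate, which is protonated at the carbon next to the carbonyl (future C8) and so returns the conjugated tetrasubstituted enone of ring C. C8a is controlled by C3a (C5 of 33): the three-atom tether reaches only the face of the seven-membered ring on which it stands, so the fusion is cis. C1 is controlled in the chair-like 5-exo transition state, where the bulky samarium-bound oxygen turns away from the developing enolate, putting the hydroxyl anti to C8 and the methyl syn, again relative to C3a. The step needs selectivity between the two enones, which the substrate provides because the β-carbon of the other enone is fully substituted and flanked by the quaternary carbon; it must also stop before the product enone is reduced, which the stoichiometry and low temperature should ensure. The free hydroxyls of the left half only ligate samarium and act as an internal proton source.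

## Compound list

1 | geranyl acetate | CC(C)=CCC/C(C)=C/COC(C)=O | starting material
2 | (2E)-5-[(2S)-3,3-dimethyloxiran-2-yl]-3-methylpent-2-en-1-yl acetate | CC(=O)OC/C=C(C)/CC[C@@H]1OC1(C)C | intermediate
3 | (2E)-5-[(2S)-3,3-dimethyloxiran-2-yl]-3-methylpent-2-en-1-ol | OC/C=C(C)/CC[C@@H]1OC1(C)C | intermediate
4 | (2E)-5-[(2S)-3,3-dimethyloxiran-2-yl]-3-methylpent-2-en-1-yl methanesulfonate (not isolated) | CS(=O)(=O)OC/C=C(C)/CC[C@@H]1OC1(C)C | intermediate
5 | (2S)-3-[(3E)-5-bromo-3-methylpent-3-en-1-yl]-2,2-dimethyloxirane | BrC/C=C(C)/CC[C@@H]1OC1(C)C | intermediate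
6 | dimethyl (2-oxopropyl)phosphonate | COP(=O)(OC)CC(C)=O | starting material
7 | sodium lithium 1,3-dianion of dimethyl (2-oxopropyl)phosphonate (not isolated) | [Na+].[Li+].COP(=O)(OC)[CH-]C(=O)[CH2-] | intermediate
8 | dimethyl {(5E)-8-[(2S)-3,3-dimethyloxiran-2-yl]-6-methyl-2-oxooct-5-en-1-yl}phosphonate | COP(=O)(OC)CC(=O)CC/C=C(C)/CC[C@@H]1OC1(C)C | intermediate
9 | benzyloxyacetaldehyde | O=CCOCc1ccccc1 | starting material
10 | (2E,7E)-1-(benzyloxy)-10-[(2S)-3,3-dimethyloxiran-2-yl]-8-methyldeca-2,7-dien-4-one | O=C(/C=C/COCc1ccccc1)CC/C=C(C)/CC[C@@H]1OC1(C)C | intermediate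
11 | (2E)-1-(benzyloxy)-6-[(2R,3R)-3-{2-[(2S)-3,3-dimethyloxiran-2-yl]ethyl}-3-methyloxiran-2-yl]hex-2-en-4-one | O=C(/C=C/COCc1ccccc1)CC[C@H]1O[C@]1(C)CC[C@@H]1OC1(C)C | intermediate
12 | {[(3Z)-1-(benzyloxy)-6-[(2R,3R)-3-{2-[(2S)-3,3-dimethyloxiran-2-yl]ethyl}-3-methyloxiran-2-yl]hex-3-en-4-yl]oxy}(tert-butyl)dimethylsilane | CC(C)(C)[Si](C)(C)O/C(CC[C@H]1O[C@]1(C)CC[C@@H]1OC1(C)C)=C\CCOCc1ccccc1 | intermediate
13 | (3S,5aR,6R,9aR)-6-[2-(benzyloxy)ethyl]-3-[(tert-butyldimethylsilyl)oxy]-2,2,5a-trimethyloctahydro-1-benzoxepin-7(2H)-one | c1ccccc1COCC[C@@H]1[C@@]2(C)CC[C@H](O[Si](C)(C)C(C)(C)C)C(C)(C)O[C@@H]2CCC1=O | intermediate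
14 | (3S,5aR,6R,7S,9aR)-6-[2-(benzyloxy)ethyl]-3-[(tert-butyldimethylsilyl)oxy]-2,2,5a,7-tetramethyldecahydro-1-benzoxepin-7-ol | c1ccccc1COCC[C@@H]1[C@@]2(C)CC[C@H](O[Si](C)(C)C(C)(C)C)C(C)(C)O[C@@H]2CC[C@]1(C)O | intermediate
15 | benzyl 2-(BxSi)ethyl ether; (3S,5aR,6R,7S,9aR)-6-[2-(benzyloxy)ethyl]-3-[(tert-butyldimethylsilyl)oxy]-2,2,5a,7-tetramethyl-7-[(triethylsilyl)oxy]decahydro-1-benzoxepine | c1ccccc1COCC[C@@H]1[C@@]2(C)CC[C@H](O[Si](C)(C)C(C)(C)C)C(C)(C)O[C@@H]2CC[C@]1(C)O[Si](CC)(CC)CC | intermediate
16 | 2-(BxSi)ethan-1-ol | OCC[C@@H]1[C@@]2(C)CC[C@H](O[Si](C)(C)C(C)(C)C)C(C)(C)O[C@@H]2CC[C@]1(C)O[Si](CC)(CC)CC | intermediate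
17 | (3S,5aR,6R,7S,9aR)-3-[(tert-butyldimethylsilyl)oxy]-6-(2-iodoethyl)-2,2,5a,7-tetramethyl-7-[(triethylsilyl)oxy]decahydro-1-benzoxepine | ICC[C@@H]1[C@@]2(C)CC[C@H](O[Si](C)(C)C(C)(C)C)C(C)(C)O[C@@H]2CC[C@]1(C)O[Si](CC)(CC)CC | intermediate
18 | 2-methylcyclohexane-1,3-dione | CC1C(=O)CCCC1=O | starting material
19 | 3-ethoxy-2-methylcyclohex-2-en-1-one | CCOC1=C(C)C(=O)CCC1 | intermediate
20 | 3-ethoxy-2,6-dimethylcyclohex-2-en-1-one (racemic, not isolated) | CCOC1=C(C)C(=O)C(C)CC1 | intermediate
21 | 3-ethoxy-2,6,6-trimethylcyclohex-2-en-1-one | CCOC1=C(C)C(=O)C(C)(C)CC1 | intermediate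
22 | [2-(BxSi)ethyl]lithium (not isolated) | [Li]CC[C@@H]1[C@@]2(C)CC[C@H](O[Si](C)(C)C(C)(C)C)C(C)(C)O[C@@H]2CC[C@]1(C)O[Si](CC)(CC)CC | intermediate
23 | lithium 1-[2-(BxSi)ethyl]-3-ethoxy-2,6,6-trimethylcyclohex-2-en-1-olate (both C1 epimers, not isolated) | CCOC1=C(C)C(O[Li])(CC[C@@H]2[C@@]3(C)CC[C@H](O[Si](C)(C)C(C)(C)C)C(C)(C)O[C@@H]3CC[C@]2(C)O[Si](CC)(CC)CC)C(C)(C)CC1 | intermediate
24 | 3-[2-(BxSi)ethyl]-2,4,4-trimethylcyclohex-2-en-1-one | CC1=C(CC[C@@H]2[C@@]3(C)CC[C@H](O[Si](C)(C)C(C)(C)C)C(C)(C)O[C@@H]3CC[C@]2(C)O[Si](CC)(CC)CC)C(C)(C)CCC1=O | intermediate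
25 | trimethyl({4,4,6-trimethyl-5-[2-(BxSi)ethyl]cyclohexa-1,5-dien-1-yl}oxy)silane (not isolated) | CC1=C(CC[C@@H]2[C@@]3(C)CC[C@H](O[Si](C)(C)C(C)(C)C)C(C)(C)O[C@@H]3CC[C@]2(C)O[Si](CC)(CC)CC)C(C)(C)CC=C1O[Si](C)(C)C | intermediate
26 | 3-[2-(BxSi)ethyl]-2,4,4-trimethylcyclohexa-2,5-dien-1-one | CC1=C(CC[C@@H]2[C@@]3(C)CC[C@H](O[Si](C)(C)C(C)(C)C)C(C)(C)O[C@@H]3CC[C@]2(C)O[Si](CC)(CC)CC)C(C)(C)C=CC1=O | intermediate
27 | 2-(2-bromoethyl)-2-methyl-1,3-dioxolane | CC1(CCBr)OCCO1 | starting material
28 | [2-(2-methyl-1,3-dioxolan-2-yl)ethyl]magnesium bromide (not isolated) | CC1(CC[Mg]Br)OCCO1 | intermediate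
29 | trimethyl({(3R)-4,4,6-trimethyl-3-[2-(2-methyl-1,3-dioxolan-2-yl)ethyl]-5-[2-(BxSi)ethyl]cyclohexa-1,5-dien-1-yl}oxy)silane | CC1=C(CC[C@@H]2[C@@]3(C)CC[C@H](O[Si](C)(C)C(C)(C)C)C(C)(C)O[C@@H]3CC[C@]2(C)O[Si](CC)(CC)CC)C(C)(C)[C@H](CCC2(C)OCCO2)C=C1O[Si](C)(C)C | intermediate
30 | (5R)-2,4,4-trimethyl-5-[2-(2-methyl-1,3-dioxolan-2-yl)ethyl]-3-[2-(BxSi)ethyl]-1-[(trimethylsilyl)oxy]bicyclo[4.1.0]hept-2-ene (C1 and C6 not specified) | CC1=C(CC[C@@H]2[C@@]3(C)CC[C@H](O[Si](C)(C)C(C)(C)C)C(C)(C)O[C@@H]3CC[C@]2(C)O[Si](CC)(CC)CC)C(C)(C)[C@H](CCC2(C)OCCO2)C2CC12O[Si](C)(C)C | intermediate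
31 | (5S)-6-chloro-2,4,4-trimethyl-5-[2-(2-methyl-1,3-dioxolan-2-yl)ethyl]-3-[2-(BxSi)ethyl]cyclohept-2-en-1-one (both C6 epimers; C5 unchanged in space, descriptor changed by priority only; not isolated) | CC1=C(CC[C@@H]2[C@@]3(C)CC[C@H](O[Si](C)(C)C(C)(C)C)C(C)(C)O[C@@H]3CC[C@]2(C)O[Si](CC)(CC)CC)C(C)(C)[C@H](CCC2(C)OCCO2)C(Cl)CC1=O | intermediate
32 | (5R)-2,4,4-trimethyl-5-[2-(2-methyl-1,3-dioxolan-2-yl)ethyl]-3-[2-(BxSi)ethyl]cyclohepta-2,6-dien-1-one | CC1=C(CC[C@@H]2[C@@]3(C)CC[C@H](O[Si](C)(C)C(C)(C)C)C(C)(C)O[C@@H]3CC[C@]2(C)O[Si](CC)(CC)CC)C(C)(C)[C@H](CCC2(C)OCCO2)C=CC1=O | intermediate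
33 | (5R)-2,4,4-trimethyl-5-(3-oxobutyl)-3-[2-(BxOH)ethyl]cyclohepta-2,6-dien-1-one | CC1=C(CC[C@@H]2[C@@]3(C)CC[C@H](O)C(C)(C)O[C@@H]3CC[C@]2(C)O)C(C)(C)[C@H](CCC(C)=O)C=CC1=O | intermediate
34 | (1R,3aR,8aR)-1-hydroxy-1,4,4,6-tetramethyl-5-[2-(BxOH)ethyl]-2,3,3a,4,8,8a-hexahydroazulen-7(1H)-one | CC1=C(CC[C@@H]2[C@@]3(C)CC[C@H](O)C(C)(C)O[C@@H]3CC[C@]2(C)O)C(C)(C)[C@@H]2CC[C@@](C)(O)[C@@H]2CC1=O | target

## Step count and risk

Total: 21 steps. Longest linear sequence: 19 steps (steps 1–12 and 15–21, from geranyl acetate 1); the ring C building block 21 takes 2 steps (13–14).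

**Step 21 (key step).** The most likely failure is that the dienone radical anion is protonated and reduced further before the C–C bond forms (simple conjugate reduction). The second is closure with poor facial selectivity at the carbinol carbon, because the ketyl is less tightly organised when the enone is the first group to be reduced. The fallback separates the C–C bond formation from the creation of the carbinol. It sets out from 32 and comes back at 34. Selective hydrolysis of the dioxolane (pyridinium p-toluenesulfonate, wet acetone) gives the silyl-protected methyl ketone F1. Kinetic deprotonation of the methyl group (KN(SiMe3)2, THF, −78 °C) and PhNTf2 give the alkenyl triflate F2. An intramolecular reductive Heck reaction (Pd(OAc)2, PPh3, HCO2Na, DMF, 60 °C) adds the alkenyl group 5-exo to the β-carbon of the disubstituted enone, and the palladium enolate, which has no syn β-hydrogen, is reduced by formate to the cis-fused exocyclic methylene compound F3. Mukaiyama hydration (Co(acac)2, PhSiH3, O2, i-PrOH) should deliver oxygen to the tertiary radical from the face of the ring-fusion hydrogens, giving the bis-silyl ether F4 of the target, and 3 M aq. HCl then gives 34.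

**Step 8.** The enol ether may capture the silyl-activated internal oxirane directly, so that the carbocycle forms without the oxygen relay. The hindered trisubstituted enol ether may also be too slow, so that the epoxonium ion is lost by elimination or the enol ether by protodesilylation. The fallback changes the terminating nucleophile to the better-precedented allylsilane and accepts an oxidative cleavage. It sets out from 12 and comes back at 13. The lithium enolate is released from 12 (MeLi, THF, 0 °C) and trapped with PhNTf2 as the (Z)-enol triflate F5. Kumada coupling (Me3SiCH2MgCl, Pd(PPh3)4, THF) gives the allylsilane F6. The cascade (TBSOTf, 2,6-di-tert-butyl-4-methylpyridine, CH2Cl2, −78 °C) gives the exocyclic methylene compound F7. Lemieux–Johnson cleavage (OsO4 cat., NaIO4, 2,6-lutidine, dioxane–water) returns ketone 13.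

**Step 17.** Catalyst control may be insufficient at a β-carbon flanked by a quaternary centre, and 1,2-addition may compete. The resulting C5 epimers would differ only at a centre remote from the left half and would be hard to separate. The fallback is a rhodium-catalysed Hayashi–Miyaura addition, which has a different selectivity model and no basic organometallic. It sets out from 26 and comes back at 29. The alkenylboronic ester F8 is added with [Rh(OH)(cod)]2 and BINAP (the antipode that gives the required face) in dioxane–water to give the alkenyl ketone F9. Hydrogenation of the disubstituted alkene only (H2, RhCl(PPh3)3, benzene) gives the saturated ketone F10, and kinetic enolisation and silylation (LiN(i-Pr)2, TMSCl, THF, −78 °C) give 29.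

**Step 15.** Addition to a carbonyl flanked by a quaternary carbon and a substituted alkene carbon may be slow, so that the alkyllithium acts as a base (γ-deprotonation of the vinylogous ester) or suffers migration of the silyl group from the C7′ oxygen to carbon. The fallback replaces carbonyl addition by cross-coupling followed by oxidation. It sets out from 17 and comes back at 24. The alkyllithium from 17 is trapped at −78 °C with B-methoxy-9-borabicyclo[3.3.1]nonane, and the borinate is coupled (PdCl2(dppf), Cs2CO3, DMF–water) with the enol triflate F11, made from 2,2,6-trimethylcyclohexanone, to give the tetrasubstituted cyclohexene F12. Allylic oxidation at the ring methylene next to the methyl-bearing alkene carbon (CrO3·3,5-dimethylpyrazole, CH2Cl2, −20 °C) gives enone 24. The regioselectivity of this oxidation against the bridge methylene is the weak point of the fallback.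

## Further compounds

F1 | step 21 | (5R)-2,4,4-trimethyl-5-(3-oxobutyl)-3-[2-(BxSi)ethyl]cyclohepta-2,6-dien-1-one | CC1=C(CC[C@@H]2[C@@]3(C)CC[C@H](O[Si](C)(C)C(C)(C)C)C(C)(C)O[C@@H]3CC[C@]2(C)O[Si](CC)(CC)CC)C(C)(C)[C@H](CCC(C)=O)C=CC1=O
F2 | step 21 | 4-{(1R)-2,2,4-trimethyl-5-oxo-3-[2-(BxSi)ethyl]cyclohepta-3,6-dien-1-yl}but-1-en-2-yl trifluoromethanesulfonate | CC1=C(CC[C@@H]2[C@@]3(C)CC[C@H](O[Si](C)(C)C(C)(C)C)C(C)(C)O[C@@H]3CC[C@]2(C)O[Si](CC)(CC)CC)C(C)(C)[C@H](CCC(=C)OS(=O)(=O)C(F)(F)F)C=CC1=O
F3 | step 21 | (3aR,8aR)-4,4,6-trimethyl-1-methylidene-5-[2-(BxSi)ethyl]-2,3,3a,4,8,8a-hexahydroazulen-7(1H)-one (cis-fused) | CC1=C(CC[C@@H]2[C@@]3(C)CC[C@H](O[Si](C)(C)C(C)(C)C)C(C)(C)O[C@@H]3CC[C@]2(C)O[Si](CC)(CC)CC)C(C)(C)[C@@H]2CCC(=C)[C@@H]2CC1=O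
F4 | step 21 | (1R,3aR,8aR)-1-hydroxy-1,4,4,6-tetramethyl-5-[2-(BxSi)ethyl]-2,3,3a,4,8,8a-hexahydroazulen-7(1H)-one | CC1=C(CC[C@@H]2[C@@]3(C)CC[C@H](O[Si](C)(C)C(C)(C)C)C(C)(C)O[C@@H]3CC[C@]2(C)O[Si](CC)(CC)CC)C(C)(C)[C@@H]2CC[C@@](C)(O)[C@@H]2CC1=O
F5 | step 8 | (3Z)-1-(benzyloxy)-6-[(2R,3R)-3-{2-[(2S)-3,3-dimethyloxiran-2-yl]ethyl}-3-methyloxiran-2-yl]hex-3-en-4-yl trifluoromethanesulfonate | FC(F)(F)S(=O)(=O)O/C(CC[C@H]1O[C@]1(C)CC[C@@H]1OC1(C)C)=C\CCOCc1ccccc1
F6 | step 8 | {(2Z)-5-(benzyloxy)-2-[2-((2R,3R)-3-{2-[(2S)-3,3-dimethyloxiran-2-yl]ethyl}-3-methyloxiran-2-yl)ethyl]pent-2-en-1-yl}trimethylsilane | C[Si](C)(C)C/C(CC[C@H]1O[C@]1(C)CC[C@@H]1OC1(C)C)=C\CCOCc1ccccc1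
F7 | step 8 | (3S,5aR,6S,9aR)-6-[2-(benzyloxy)ethyl]-3-[(tert-butyldimethylsilyl)oxy]-2,2,5a-trimethyl-7-methylidenedecahydro-1-benzoxepine | c1ccccc1COCC[C@@H]1[C@@]2(C)CC[C@H](O[Si](C)(C)C(C)(C)C)C(C)(C)O[C@@H]2CCC1=C
F8 | step 17 | 4,4,5,5-tetramethyl-2-[(E)-2-(2-methyl-1,3-dioxolan-2-yl)ethenyl]-1,3,2-dioxaborolane | CC1(/C=C/B2OC(C)(C)C(C)(C)O2)OCCO1
F9 | step 17 | (5S)-2,4,4-trimethyl-5-[(E)-2-(2-methyl-1,3-dioxolan-2-yl)ethenyl]-3-[2-(BxSi)ethyl]cyclohex-2-en-1-one | CC1=C(CC[C@@H]2[C@@]3(C)CC[C@H](O[Si](C)(C)C(C)(C)C)C(C)(C)O[C@@H]3CC[C@]2(C)O[Si](CC)(CC)CC)C(C)(C)[C@H](/C=C/C2(C)OCCO2)CC1=O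
F10 | step 17 | (5R)-2,4,4-trimethyl-5-[2-(2-methyl-1,3-dioxolan-2-yl)ethyl]-3-[2-(BxSi)ethyl]cyclohex-2-en-1-one | CC1=C(CC[C@@H]2[C@@]3(C)CC[C@H](O[Si](C)(C)C(C)(C)C)C(C)(C)O[C@@H]3CC[C@]2(C)O[Si](CC)(CC)CC)C(C)(C)[C@H](CCC2(C)OCCO2)CC1=O
F11 | step 15 | 2,6,6-trimethylcyclohex-1-en-1-yl trifluoromethanesulfonate | CC1=C(OS(=O)(=O)C(F)(F)F)C(C)(C)CCC1
F12 | step 15 | (3S,5aR,6R,7S,9aR)-3-[(tert-butyldimethylsilyl)oxy]-2,2,5a,7-tetramethyl-7-[(triethylsilyl)oxy]-6-[2-(2,6,6-trimethylcyclohex-1-en-1-yl)ethyl]decahydro-1-benzoxepine | CC1=C(CC[C@@H]2[C@@]3(C)CC[C@H](O[Si](C)(C)C(C)(C)C)C(C)(C)O[C@@H]3CC[C@]2(C)O[Si](CC)(CC)CC)C(C)(C)CCC1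
A1 | alternative 1 | (4R)-4-[(tert-butyldimethylsilyl)oxy]-3-methylcyclohex-2-en-1-one | CC1=CC(=O)CC[C@H]1O[Si](C)(C)C(C)(C)C
A2 | alternative 1 | (4-methylpent-3-en-1-yl)magnesium bromide | CC(C)=CCC[Mg]Br
A3 | alternative 1 | methyl acrylate | COC(=O)C=C
A4 | alternative 1 | ring B keto ester, methyl 3-[(1R,2R,3R)-3-[(tert-butyldimethylsilyl)oxy]-2-methyl-2-(4-methylpent-3-en-1-yl)-6-oxocyclohexyl]propanoate | COC(=O)CC[C@@H]1[C@@](C)(CCC=C(C)C)[C@H](O[Si](C)(C)C(C)(C)C)CCC1=O
A5 | alternative 2 | (3Z)-6-[(2R,3R)-3-{2-[(2S)-3,3-dimethyloxiran-2-yl]ethyl}-3-methyloxiran-2-yl]-4-[(trimethylsilyl)methyl]hex-3-en-1-yl pivalate | CC(C)(C)C(=O)OCC/C=C(C[Si](C)(C)C)/CC[C@H]1O[C@]1(C)CC[C@@H]1OC1(C)C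
A6 | alternative 2 | 2-[(3S,5aR,6S,9aR)-3-hydroxy-2,2,5a-trimethyl-7-methylidenedecahydro-1-benzoxepin-6-yl]ethyl pivalate | CC(C)(C)C(=O)OCC[C@@H]1[C@@]2(C)CC[C@H](O)C(C)(C)O[C@@H]2CCC1=C
A7 | alternative 3 | (R)-linalool | C=C[C@](C)(O)CCC=C(C)C
A8 | alternative 3 | methyl (2E,4R)-4,8-dimethyl-4-[(triethylsilyl)oxy]nona-2,7-dienoate | COC(=O)/C=C/[C@](C)(O[Si](CC)(CC)CC)CCC=C(C)C
A9 | alternative 3 | methyl 2-[(1R,2R,5R)-2-methyl-5-(prop-1-en-2-yl)-2-[(triethylsilyl)oxy]cyclopentyl]acetate | CC(=C)[C@@H]1CC[C@@](C)(O[Si](CC)(CC)CC)[C@@H]1CC(=O)OC
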